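The larch run, charged at 5 mM, stood at 34.7% target at 2.50 min, and the maple run, at 20 mM, stood at 32.0%, which is 2.7 percentage points lower.

| flask | starting material | gas phase | remark | time |
|---|---|---|---|---|
| larch | 5 mM | 2.8 mM (held) | run made earlier |  |
| maple | 20 mM | 2.8 mM (held) | run made earlier |  |
| flask | 10 mM | 2.8 mM (held) |  | 2.5 min |

| run | time / min | target / % | idle adduct / % |
|---|---|---|---|
| larch | 0.167 | 1.9 | 0.6 |
| larch | 0.500 | 8.1 | 3.1 |
| larch | 0.833 | 13.7 | 5.9 |
| larch | 1.33 | 21.6 | 8.0 |
| larch | 2.00 | 29.7 | 12.2 |
| larch | 2.50 | 34.7 | 15.4 |
| maple | 0.200 | 2.1 | 0.8 |
| maple | 0.333 | 5.2 | 1.6 |
| maple | 0.500 | 6.6 | 2.7 |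
| maple | 0.833 | 13.0 | 4.3 |
| maple | 1.50 | 21.6 | 7.6 |
| maple | 2.50 | 32.0 | 12.2 |

(readings scatter by 0.5 percentage points)
1. the target and idle adduct together standing at 2.5 min, as a percentage of the starting material charged
2. the change that raises the amount of target and idle adduct together at 2.5 min, in percent of the starting material charged most ("none" if none brings more than 2 percentage points) (ochre / violet / none)
3. amount of target and idle adduct together at 2.5 min, in percent of the starting material charged, after ochre
- ochre: doubling the transfer coefficient of the gas phase, all else as stated
- violet: doubling the saturation concentration of gas phase, all else as stated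
- what is said of target includes idle adduct
- at the start none of the gas is dissolved
- the analysis behind the earlier runs scatters by 0.5 percentage points, standard deviation
- steps thought possible: target <-> isomer of the product; starting material -> side product; dissolved gas + target <-> idle adduct; starting material + dissolved gas -> target; gas phase <-> dissolved gas

The target column already counts the idle adduct, so I read that column and added nothing to it. In logarithms the two runs give the charge slope, the decades of percent yield at fixed time lost or gained per decade of c(starting material): −0.0584. At fixed c(dissolved gas), a slope of zero is what pseudo-first-order consumption of starting material shows. The flask's 10 mM lies midway between the runs in logarithms, so I estimated 33.3%.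

My doubt was that the slope rests on two scattered readings. At the midpoint, however, an error in the slope cancels, and 0.35 points of scatter remains. A second doubt was the last pair of readings; the pair at 0.833 min gave −0.0378, also small and negative.

For ochre I took the gas shortfall as proportional to charge over transfer coefficient, so doubling the coefficient at 10 mM should act like the 5 mM charge: 34.7%, a gain of 1.4 points, below the 2 points mark. That gain carries the same 0.35 points, yet stays under the mark. Violet doubles the saturation concentration of the gas phase; I expected c(dissolved gas) to follow it, and the step from starting material to target should then act like a doubled clock. The larch run's time exponent of 0.751 gave 56.0%. The curve bends, but an exponent of only 0.5 still gains 14 points, so I chose violet.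

The forecast said 48%, violet and 50.7% after ochre, starting with “Summing target and adduct”; its yield stood above mine.

The flask gave 33.5%.

    target ⇌ isomer of the product (K = 0.269, k = 0.112 /min)
    starting material → side product (k = 0.0794 /min)
    dissolved gas + target ⇌ idle adduct, settled at all times (K = 257 /M)
    starting material + dissolved gas → target (k = 78.9 /M/min)
    gas phase ⇌ dissolved gas, rate k5*(csat - [dissolved gas]) (kL = 11.1 /min)

The best change was violet, gaining 22 points, while ochre reached 34.9%, a gain of 1.4 points. The forecast's excess of 14 points stood close to the flask's idle adduct, 13.6% at 2.50 min, counted in target too. Carrying the flask's result along the charge slope to 40 mM gave 30.9%, and that neighbour stood at 29.0%.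

The runs are simulated for an exercise.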